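The route rests on the C3–C4 bond of ring C in the top (epiafzelechin) unit. Because O7 of ring A lies para to C4a, C4 can be held as the exocyclic carbon of a para-quinone methide, while C3 is an aldehyde: two electrophiles. Two electrons from SmI2 reverse the polarity of C4, which then attacks the aldehyde, closing ring C, setting C3 and C4 and freeing the 7-hydroxyl in one operation. The precursor is an (R)-2-aryloxy-2-(4-benzyloxyphenyl)acetaldehyde (C2 already in place) whose aryloxy group is the ring A quinone methide carrying the benzylated epicatechin-(4β→8)-epicatechin dimer on its methide carbon.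

Key step: step 13

Assumptions: (S)-4-hydroxymandelic acid is bought as the single enantiomer. The diaryl carbinols are carried as mixtures of epimers at the carbinol carbon and the quinone methide is drawn without alkene geometry, since that carbon becomes the C4 anion and neither element survives.

Step 1
Reactants: 1 (−)-epicatechin
Product: 2 5,7,3′,4′-tetra-O-benzyl-(−)-epicatechin
Conditions: BnBr (4.4 equiv), K2CO3, DMF, 0 °C to rt
Reagents that add atoms: benzyl bromide, BrCc1ccccc1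
Why: Williamson etherification in which carbonate deprotonates only the four phenols, so the secondary 3-hydroxyl stays free and C2 and C3 are untouched.

Step 2
Reactants: 2 5,7,3′,4′-tetra-O-benzyl-(−)-epicatechin
Product: 3 3,5,7,3′,4′-penta-O-benzyl-(−)-epicatechin
Conditions: NaH, BnBr, n-Bu4NI (cat.), THF/DMF, 0 °C to rt
Reagents that add atoms: benzyl bromide, BrCc1ccccc1
Why: Williamson etherification of the secondary alcohol through its sodium alkoxide; with no free phenol left the base has no path to open ring C, so C2 and C3 keep their configuration.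

Step 3
Reactants: 3 3,5,7,3′,4′-penta-O-benzyl-(−)-epicatechin
Product: 4 8-bromo-3,5,7,3′,4′-penta-O-benzyl-(−)-epicatechin
Conditions: NBS (1.0 equiv), CH2Cl2, −78 °C to 0 °C
Reagents that add atoms: N-bromosuccinimide, O=C1CCC(=O)N1Br
Why: Electrophilic aromatic bromination, which should be selective for C8 of ring A (flanked by O1 and O7), the most nucleophilic position of benzylated flavan-3-ols.

Step 4
Reactants: 4 8-bromo-3,5,7,3′,4′-penta-O-benzyl-(−)-epicatechin
Product: 5 8-bromo-4β-(2-ethoxyethoxy)-3,5,7,3′,4′-penta-O-benzylepicatechin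
Conditions: DDQ (2 equiv), EtOCH2CH2OH (5 equiv), CH2Cl2, rt
Reagents that add atoms: 2-ethoxyethanol, CCOCCO
Why: Benzylic oxidation by hydride abstraction at C4 gives a cation stabilised by ring A, which the alcohol should trap anti to the 3-benzyloxy group (3,4-trans ether); this C4 configuration is erased again in step 5.

Step 5
Reactants: 5 8-bromo-4β-(2-ethoxyethoxy)-3,5,7,3′,4′-penta-O-benzylepicatechin; 3 3,5,7,3′,4′-penta-O-benzyl-(−)-epicatechin (2.5 equiv)
Product: 6 8-bromo-deca-O-benzyl-epicatechin-(4β→8)-epicatechin (bromine at C8 of the upper unit)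
Conditions: TMSOTf (0.2 equiv), CH2Cl2, −78 °C; Et3N quench
Reagents that add atoms: none
Why: Lewis-acid Friedel–Crafts flavanylation in which the C4 cation from 5 is attacked by C8 of 3 on the β face, anti to the α-oriented 3-benzyloxy and 2-aryl groups, which sets the 4β (3,4-trans) interflavan centre; the bromine blocks self-condensation of 5 and marks C8 of the upper unit for step 10.

Step 6
Reactants: 7 2,4,6-trihydroxybenzaldehyde
Product: 8 2,6-dihydroxy-4-(triisopropylsilyloxy)benzaldehyde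
Conditions: TIPSCl (1.0 equiv), imidazole, DMF, 0 °C
Reagents that add atoms: triisopropylsilyl chloride, CC(C)[Si](Cl)(C(C)C)C(C)C
Why: Silylation with one equivalent of a bulky chlorosilane should go to the para hydroxyl, the most acidic and least hindered one and the only one that cannot hydrogen-bond to the formyl group.

Step 7
Reactants: 8 2,6-dihydroxy-4-(triisopropylsilyloxy)benzaldehyde
Product: 9 2-benzyloxy-6-hydroxy-4-(triisopropylsilyloxy)benzaldehyde
Conditions: BnOH (1.0 equiv), PPh3, DIAD, THF, 0 °C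
Reagents that add atoms: benzyl alcohol, OCc1ccccc1
Why: Mitsunobu etherification under neutral conditions that spare the aryl silyl ether; the two ortho hydroxyls are equivalent, and after the first benzylation the remaining one is locked in a hydrogen bond to the formyl group, which slows a second alkylation.

Step 8
Reactants: 10 (S)-4-hydroxymandelic acid
Product: 11 benzyl (S)-2-(4-benzyloxyphenyl)-2-hydroxyacetate
Conditions: BnBr (2.1 equiv), K2CO3, DMF, rt
Reagents that add atoms: benzyl bromide, BrCc1ccccc1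
Why: O-alkylation of the carboxylate and the phenoxide (Williamson type) by a base too weak to deprotonate the secondary hydroxyl or the α-C–H, so the S centre is kept.

Step 9
Reactants: 9 2-benzyloxy-6-hydroxy-4-(triisopropylsilyloxy)benzaldehyde; 11 benzyl (S)-2-(4-benzyloxyphenyl)-2-hydroxyacetate
Product: 12 benzyl (R)-2-(4-benzyloxyphenyl)-2-[3-benzyloxy-2-formyl-5-(triisopropylsilyloxy)phenoxy]acetate
Conditions: PPh3, DIAD, toluene, 0 °C to rt
Reagents that add atoms: none
Why: Mitsunobu reaction in which the acidic phenol of 9 displaces the activated hydroxyl of 11 by SN2 with inversion (S to R), the α-ester group disfavouring ionisation of the benzylic carbon; this R centre is C2 of the top unit.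

Step 10
Reactants: 6 8-bromo-deca-O-benzyl-epicatechin-(4β→8)-epicatechin; 12 benzyl (R)-2-(4-benzyloxyphenyl)-2-[3-benzyloxy-2-formyl-5-(triisopropylsilyloxy)phenoxy]acetate
Product: 15 diaryl carbinol ester (benzyl ester, silyl ether, epimers at the carbinol carbon), via 8-lithio dimer 13 (not isolated), via 8-dichlorocerio dimer 14 (not isolated)
Conditions: t-BuLi (2.1 equiv), THF, −78 °C; CeCl3 (anhydrous, 1.3 equiv), −78 °C; 12 (1.2 equiv), −78 °C; AcOH, then aq NH4Cl
Reagents that add atoms: none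
Why: Bromine–lithium exchange at C8 and transmetallation give the weakly basic, carbonyl-selective aryl cerium dichloride, which should undergo 1,2-addition to the hindered aryl aldehyde of 12 without attacking the benzyl ester or removing its acidic α-hydrogen; the new carbinol centre is erased in step 12.

Step 11
Reactants: 15 diaryl carbinol ester
Product: 16 diaryl carbinol aldehyde (silyl ether, epimers at the carbinol carbon)
Conditions: i-Bu2AlH (2.3 equiv), CH2Cl2, −78 °C; MeOH, then aq KNaC4H4O6 (potassium sodium tartrate)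
Reagents that add atoms: none
Why: Partial reduction of an ester with i-Bu2AlH at −78 °C, where the α-aryloxy oxygen chelates aluminium and holds the tetrahedral hemiacetal until the cold quench; the carbinol only consumes one hydride as its aluminium alkoxide, and 16 is used without delay.

Step 12
Reactants: 16 diaryl carbinol aldehyde
Product: 18 (R)-2-aryloxy-2-(4-benzyloxyphenyl)acetaldehyde whose aryl group is the ring A para-quinone methide bearing the benzylated dimer, via phenol carbinol aldehyde 17 (not isolated)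
Conditions: TBAF (1.1 equiv), AcOH (1.5 equiv), 4 Å MS, THF, −20 °C to 0 °C; crude 18 used at once
Reagents that add atoms: none
Why: Fluoride cleaves the aryl silyl ether under acetic acid buffering, and the freed para-hydroxy benzhydrol between two electron-rich rings should lose water by 1,6-elimination to the push–pull stabilised para-quinone methide; the cold, near-neutral medium protects the epimerisable C2–H next to the aldehyde.

Step 13
Reactants: 18 quinone methide aldehyde
Product: 20 dodeca-O-benzyl epiafzelechin-(4β→8)-epicatechin-(4β→8)-epicatechin with free 3-hydroxyl and 7-hydroxyl on the top unit, via C4 organosamarium phenoxide 19 (not isolated)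
Conditions: SmI2 (2.5 equiv, 0.1 M in THF) added to 18 in THF, −78 °C; then aq NH4Cl
Reagents that add atoms: none
Why: Proposed new method: SmI2 should transfer one electron to the cross-conjugated dienone of ring A, the most easily reduced π system of 18, giving a samarium phenoxide at O7 and a diarylmethyl radical at C4 that accepts a second electron to become the benzylic organosamarium 19, which adds to the tethered aldehyde carbon C3; the closest known reaction types are SmI2 Barbier-type cyclisations of halo carbonyl compounds and SmI2 reductive couplings of carbonyl groups with conjugate acceptors, and should the aldehyde be reduced first, its ketyl would attack the same methide carbon and form the same bond. Ring C closes by 6-exo-trig attack of C4 on the aldehyde carbonyl. C4 is controlled by peri (allylic) strain with the 5-benzyloxy group, which keeps the C4 hydrogen in the plane of ring A and the dimer substituent quasi-axial, on the face opposite the equatorial C2 aryl group whose R centre is already fixed. C3 is controlled by the chair-like transition state in which the carbonyl oxygen sits axial, anti to the C4 aryl group and gauche to O1 so that trivalent samarium can bridge O3 and O1, whereas an equatorial O3 would be gauche to both flanking aryl groups; together this gives 2,3-cis and 3,4-trans. The step needs reduction of the quinone methide ahead of the α-aryloxy aldehyde and carbon–carbon bond formation ahead of protonation or epimerisation at C2, which the easy reduction of the quinone methide, the absence of a proton source and −78 °C should secure.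

Step 14
Reactants: 20 dodeca-O-benzyl trimer
Product: 21 epiafzelechin-(4β→8)-epicatechin-(4β→8)-epicatechin (CNP0158921.2)
Conditions: H2 (1 atm), Pd(OH)2 on carbon, THF/MeOH/H2O, rt
Reagents that add atoms: none
Why: Catalytic hydrogenolysis should remove all twelve benzyl ethers (ten aryl, two secondary alkyl) while mild pressure leaves the C2–O1 and interflavan benzylic bonds intact, so no stereocentre is touched.

Compound list

1 | (−)-epicatechin, (2R,3R) | O[C@@H]1Cc2c(O)cc(O)cc2O[C@@H]1c1ccc(O)c(O)c1 | starting material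
2 | 5,7,3′,4′-tetra-O-benzyl-(−)-epicatechin | O[C@@H]1Cc2c(OCc5ccccc5)cc(OCc5ccccc5)cc2O[C@@H]1c1ccc(OCc5ccccc5)c(OCc5ccccc5)c1 | intermediate
3 | 3,5,7,3′,4′-penta-O-benzyl-(−)-epicatechin | O(Cc5ccccc5)[C@@H]1Cc2c(OCc5ccccc5)cc(OCc5ccccc5)cc2O[C@@H]1c1ccc(OCc5ccccc5)c(OCc5ccccc5)c1 | intermediate
4 | 8-bromo-3,5,7,3′,4′-penta-O-benzyl-(−)-epicatechin | O(Cc5ccccc5)[C@@H]1Cc2c(OCc5ccccc5)cc(OCc5ccccc5)c(Br)c2O[C@@H]1c1ccc(OCc5ccccc5)c(OCc5ccccc5)c1 | intermediate
5 | 8-bromo-4β-(2-ethoxyethoxy)-3,5,7,3′,4′-penta-O-benzylepicatechin (3,4-trans) | O(Cc5ccccc5)[C@@H]1[C@@H](OCCOCC)c2c(OCc5ccccc5)cc(OCc5ccccc5)c(Br)c2O[C@@H]1c1ccc(OCc5ccccc5)c(OCc5ccccc5)c1 | intermediate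
6 | 8-bromo-deca-O-benzyl-epicatechin-(4β→8)-epicatechin, bromine on the upper unit | Brc3c(OCc5ccccc5)cc(OCc5ccccc5)c4c3O[C@H](c3ccc(OCc5ccccc5)c(OCc5ccccc5)c3)[C@H](OCc5ccccc5)[C@H]4c3c(OCc5ccccc5)cc(OCc5ccccc5)c4c3O[C@H](c3ccc(OCc5ccccc5)c(OCc5ccccc5)c3)[C@H](OCc5ccccc5)C4 | intermediate
7 | 2,4,6-trihydroxybenzaldehyde | O=Cc1c(O)cc(O)cc1O | starting material
8 | 2,6-dihydroxy-4-(triisopropylsilyloxy)benzaldehyde | O=Cc1c(O)cc(O[Si](C(C)C)(C(C)C)C(C)C)cc1O | intermediate
9 | 2-benzyloxy-6-hydroxy-4-(triisopropylsilyloxy)benzaldehyde | O=Cc1c(O)cc(O[Si](C(C)C)(C(C)C)C(C)C)cc1OCc1ccccc1 | intermediate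
10 | (S)-4-hydroxymandelic acid | O[C@H](C(=O)O)c1ccc(O)cc1 | starting material
11 | benzyl (S)-2-(4-benzyloxyphenyl)-2-hydroxyacetate | O[C@H](C(=O)OCc5ccccc5)c1ccc(OCc5ccccc5)cc1 | intermediate
12 | benzyl (R)-2-(4-benzyloxyphenyl)-2-[3-benzyloxy-2-formyl-5-(triisopropylsilyloxy)phenoxy]acetate | O=C(OCc5ccccc5)[C@@H](c1ccc(OCc5ccccc5)cc1)Oc1cc(O[Si](C(C)C)(C(C)C)C(C)C)cc(OCc5ccccc5)c1C=O | intermediate
13 | 8-lithio deca-O-benzyl dimer (aryllithium at C8 of the upper unit) | [Li]c3c(OCc5ccccc5)cc(OCc5ccccc5)c4c3O[C@H](c3ccc(OCc5ccccc5)c(OCc5ccccc5)c3)[C@H](OCc5ccccc5)[C@H]4c3c(OCc5ccccc5)cc(OCc5ccccc5)c4c3O[C@H](c3ccc(OCc5ccccc5)c(OCc5ccccc5)c3)[C@H](OCc5ccccc5)C4 | intermediate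
14 | 8-dichlorocerio deca-O-benzyl dimer (aryl cerium dichloride, trivalent cerium) | Cl[Ce](Cl)c3c(OCc5ccccc5)cc(OCc5ccccc5)c4c3O[C@H](c3ccc(OCc5ccccc5)c(OCc5ccccc5)c3)[C@H](OCc5ccccc5)[C@H]4c3c(OCc5ccccc5)cc(OCc5ccccc5)c4c3O[C@H](c3ccc(OCc5ccccc5)c(OCc5ccccc5)c3)[C@H](OCc5ccccc5)C4 | intermediate
15 | benzyl (R)-2-(4-benzyloxyphenyl)-2-[3-benzyloxy-2-[hydroxy(dimer-8-yl)methyl]-5-(triisopropylsilyloxy)phenoxy]acetate, epimers at the carbinol carbon | O=C(OCc5ccccc5)[C@@H](c1ccc(OCc5ccccc5)cc1)Oc1cc(O[Si](C(C)C)(C(C)C)C(C)C)cc(OCc5ccccc5)c1C(O)c3c(OCc5ccccc5)cc(OCc5ccccc5)c4c3O[C@H](c3ccc(OCc5ccccc5)c(OCc5ccccc5)c3)[C@H](OCc5ccccc5)[C@H]4c3c(OCc5ccccc5)cc(OCc5ccccc5)c4c3O[C@H](c3ccc(OCc5ccccc5)c(OCc5ccccc5)c3)[C@H](OCc5ccccc5)C4 | intermediate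
16 | (R)-2-(4-benzyloxyphenyl)-2-[3-benzyloxy-2-[hydroxy(dimer-8-yl)methyl]-5-(triisopropylsilyloxy)phenoxy]acetaldehyde, epimers at the carbinol carbon | O=C[C@@H](c1ccc(OCc5ccccc5)cc1)Oc1cc(O[Si](C(C)C)(C(C)C)C(C)C)cc(OCc5ccccc5)c1C(O)c3c(OCc5ccccc5)cc(OCc5ccccc5)c4c3O[C@H](c3ccc(OCc5ccccc5)c(OCc5ccccc5)c3)[C@H](OCc5ccccc5)[C@H]4c3c(OCc5ccccc5)cc(OCc5ccccc5)c4c3O[C@H](c3ccc(OCc5ccccc5)c(OCc5ccccc5)c3)[C@H](OCc5ccccc5)C4 | intermediate
17 | desilylated phenol of 16 (5-hydroxy on the phenoxy ring), epimers at the carbinol carbon | O=C[C@@H](c1ccc(OCc5ccccc5)cc1)Oc1cc(O)cc(OCc5ccccc5)c1C(O)c3c(OCc5ccccc5)cc(OCc5ccccc5)c4c3O[C@H](c3ccc(OCc5ccccc5)c(OCc5ccccc5)c3)[C@H](OCc5ccccc5)[C@H]4c3c(OCc5ccccc5)cc(OCc5ccccc5)c4c3O[C@H](c3ccc(OCc5ccccc5)c(OCc5ccccc5)c3)[C@H](OCc5ccccc5)C4 | intermediate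
18 | (R)-2-aryloxy-2-(4-benzyloxyphenyl)acetaldehyde whose aryl group is the para-quinone methide of top ring A, with the benzylated dimer (through its C8) on the methide carbon; alkene geometry undefined | O=C[C@@H](c1ccc(OCc5ccccc5)cc1)OC1=CC(=O)C=C(OCc5ccccc5)C1=Cc3c(OCc5ccccc5)cc(OCc5ccccc5)c4c3O[C@H](c3ccc(OCc5ccccc5)c(OCc5ccccc5)c3)[C@H](OCc5ccccc5)[C@H]4c3c(OCc5ccccc5)cc(OCc5ccccc5)c4c3O[C@H](c3ccc(OCc5ccccc5)c(OCc5ccccc5)c3)[C@H](OCc5ccccc5)C4 | intermediate
19 | C4 benzylic organosamarium with samarium phenoxide at O7 (trivalent samarium at both sites), aldehyde still open | O=C[C@@H](c1ccc(OCc5ccccc5)cc1)Oc1cc(O[Sm](I)I)cc(OCc5ccccc5)c1C([Sm](I)I)c3c(OCc5ccccc5)cc(OCc5ccccc5)c4c3O[C@H](c3ccc(OCc5ccccc5)c(OCc5ccccc5)c3)[C@H](OCc5ccccc5)[C@H]4c3c(OCc5ccccc5)cc(OCc5ccccc5)c4c3O[C@H](c3ccc(OCc5ccccc5)c(OCc5ccccc5)c3)[C@H](OCc5ccccc5)C4 | intermediate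
20 | dodeca-O-benzyl epiafzelechin-(4β→8)-epicatechin-(4β→8)-epicatechin, free 3-OH and 7-OH on the top unit (top unit 2R,3R,4R) | O(Cc5ccccc5)c1ccc([C@H]2Oc3cc(O)cc(OCc5ccccc5)c3[C@H](c3c(OCc5ccccc5)cc(OCc5ccccc5)c4c3O[C@H](c3ccc(OCc5ccccc5)c(OCc5ccccc5)c3)[C@H](OCc5ccccc5)[C@H]4c3c(OCc5ccccc5)cc(OCc5ccccc5)c4c3O[C@H](c3ccc(OCc5ccccc5)c(OCc5ccccc5)c3)[C@H](OCc5ccccc5)C4)[C@H]2O)cc1 | intermediate
21 | epiafzelechin-(4β→8)-epicatechin-(4β→8)-epicatechin (CNP0158921.2) | Oc1ccc([C@H]2Oc3cc(O)cc(O)c3[C@H](c3c(O)cc(O)c4c3O[C@H](c3ccc(O)c(O)c3)[C@H](O)[C@H]4c3c(O)cc(O)c4c3O[C@H](c3ccc(O)c(O)c3)[C@H](O)C4)[C@H]2O)cc1 | target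

Total step count: 14.
Longest linear sequence: 10 steps (steps 1–5 and 10–14).

Steps most likely to fail

Step 13 may fail through protonation of the C4 anion (by the acidic C2–H or traces of water) before ring closure, through reductive loss of the aryloxy group if the aldehyde is reduced first, or through poor facial selectivity at C3. The fallback joins the top unit by the established cationic flavanylation; it sets out from 6 and comes back to the route at 21. Bromine–lithium exchange on 6 (t-BuLi, THF, −78 °C) and a methanol quench should give deca-O-benzyl-epicatechin-(4β→8)-epicatechin F1. (−)-Epiafzelechin, bought as a phytochemical standard (O[C@@H]1Cc2c(O)cc(O)cc2O[C@@H]1c1ccc(O)cc1), is benzylated on its three phenols (BnBr, K2CO3, DMF) to 5,7,4′-tri-O-benzylepiafzelechin F2, and DDQ with 2-ethoxyethanol converts this into the 4β-(2-ethoxyethoxy) ether F3. TMSOTf in CH2Cl2 at −78 °C should then join C4 of F3 to C8 of the upper unit of F1 (used in excess) on the β face, giving trideca-O-benzyl trimer F4, and hydrogenolysis over Pd(OH)2 on carbon gives 21.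

Step 12 may fail through epimerisation at C2 of the α-aryloxy aldehyde under fluoride, or through nucleophilic capture and oligomerisation of the quinone methide while it is released. The fallback makes the quinone methide by oxidation instead of elimination; it sets out from 15 and comes back at 18. Ionic hydrogenation (Et3SiH, CF3CO2H, CH2Cl2, −40 °C) removes the carbinol oxygen to give diarylmethane ester F5. The silyl ether is cleaved at this robust ester stage (TBAF, AcOH, THF) to phenol ester F6, and i-Bu2AlH at −78 °C gives phenol aldehyde F7. Ag2O in CH2Cl2 then oxidises the para-benzylphenol of F7 to 18 without fluoride or soluble base.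

Step 10 may fail through slow addition to the doubly ortho-substituted aldehyde, with competing deprotonation next to the ester (loss of the C2 configuration) or attack on the ester. The fallback replaces the aryl metal addition by electrophilic aromatic substitution; it sets out from 6 and 12 and comes back at 15. Bromine–lithium exchange on 6 and a methanol quench give deca-O-benzyl dimer F8 (the same compound as F1). Friedel–Crafts hydroxyalkylation of F8 with 12 (TMSOTf, CH2Cl2, −78 °C to −40 °C) should take place at C8 of the upper unit, its most nucleophilic free position, and an aqueous NaHCO3 quench of the stabilised diarylmethyl cation returns 15.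

Further compounds
F1 | step 13 | deca-O-benzyl-epicatechin-(4β→8)-epicatechin | c3c(OCc5ccccc5)cc(OCc5ccccc5)c4c3O[C@H](c3ccc(OCc5ccccc5)c(OCc5ccccc5)c3)[C@H](OCc5ccccc5)[C@H]4c3c(OCc5ccccc5)cc(OCc5ccccc5)c4c3O[C@H](c3ccc(OCc5ccccc5)c(OCc5ccccc5)c3)[C@H](OCc5ccccc5)C4
F2 | step 13 | 5,7,4′-tri-O-benzyl-(−)-epiafzelechin | c1c(OCc5ccccc5)cc(OCc5ccccc5)c2c1O[C@H](c1ccc(OCc5ccccc5)cc1)[C@H](O)C2
F3 | step 13 | 4β-(2-ethoxyethoxy)-5,7,4′-tri-O-benzylepiafzelechin | c1c(OCc5ccccc5)cc(OCc5ccccc5)c2c1O[C@H](c1ccc(OCc5ccccc5)cc1)[C@H](O)[C@H]2OCCOCC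
F4 | step 13 | trideca-O-benzyl epiafzelechin-(4β→8)-epicatechin-(4β→8)-epicatechin, free 3-OH on the top unit | O(Cc5ccccc5)c1ccc([C@H]2Oc3cc(OCc5ccccc5)cc(OCc5ccccc5)c3[C@H](c3c(OCc5ccccc5)cc(OCc5ccccc5)c4c3O[C@H](c3ccc(OCc5ccccc5)c(OCc5ccccc5)c3)[C@H](OCc5ccccc5)[C@H]4c3c(OCc5ccccc5)cc(OCc5ccccc5)c4c3O[C@H](c3ccc(OCc5ccccc5)c(OCc5ccccc5)c3)[C@H](OCc5ccccc5)C4)[C@H]2O)cc1
F5 | step 12 | benzyl (R)-2-(4-benzyloxyphenyl)-2-[3-benzyloxy-2-(dimer-8-ylmethyl)-5-(triisopropylsilyloxy)phenoxy]acetate | O=C(OCc5ccccc5)[C@@H](c1ccc(OCc5ccccc5)cc1)Oc1cc(O[Si](C(C)C)(C(C)C)C(C)C)cc(OCc5ccccc5)c1Cc3c(OCc5ccccc5)cc(OCc5ccccc5)c4c3O[C@H](c3ccc(OCc5ccccc5)c(OCc5ccccc5)c3)[C@H](OCc5ccccc5)[C@H]4c3c(OCc5ccccc5)cc(OCc5ccccc5)c4c3O[C@H](c3ccc(OCc5ccccc5)c(OCc5ccccc5)c3)[C@H](OCc5ccccc5)C4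
F6 | step 12 | benzyl (R)-2-(4-benzyloxyphenyl)-2-[3-benzyloxy-2-(dimer-8-ylmethyl)-5-hydroxyphenoxy]acetate | O=C(OCc5ccccc5)[C@@H](c1ccc(OCc5ccccc5)cc1)Oc1cc(O)cc(OCc5ccccc5)c1Cc3c(OCc5ccccc5)cc(OCc5ccccc5)c4c3O[C@H](c3ccc(OCc5ccccc5)c(OCc5ccccc5)c3)[C@H](OCc5ccccc5)[C@H]4c3c(OCc5ccccc5)cc(OCc5ccccc5)c4c3O[C@H](c3ccc(OCc5ccccc5)c(OCc5ccccc5)c3)[C@H](OCc5ccccc5)C4
F7 | step 12 | (R)-2-(4-benzyloxyphenyl)-2-[3-benzyloxy-2-(dimer-8-ylmethyl)-5-hydroxyphenoxy]acetaldehyde | O=C[C@@H](c1ccc(OCc5ccccc5)cc1)Oc1cc(O)cc(OCc5ccccc5)c1Cc3c(OCc5ccccc5)cc(OCc5ccccc5)c4c3O[C@H](c3ccc(OCc5ccccc5)c(OCc5ccccc5)c3)[C@H](OCc5ccccc5)[C@H]4c3c(OCc5ccccc5)cc(OCc5ccccc5)c4c3O[C@H](c3ccc(OCc5ccccc5)c(OCc5ccccc5)c3)[C@H](OCc5ccccc5)C4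
F8 | step 10 | deca-O-benzyl-epicatechin-(4β→8)-epicatechin (identical with F1) | c3c(OCc5ccccc5)cc(OCc5ccccc5)c4c3O[C@H](c3ccc(OCc5ccccc5)c(OCc5ccccc5)c3)[C@H](OCc5ccccc5)[C@H]4c3c(OCc5ccccc5)cc(OCc5ccccc5)c4c3O[C@H](c3ccc(OCc5ccccc5)c(OCc5ccccc5)c3)[C@H](OCc5ccccc5)C4
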